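## Retrosynthetic overview

1. Target ⇒ (O-debenzylation) ⇒ cut the pyrone C3–CH2 bond. This bond comes from a Knoevenagel-type aldol condensation of 6-ethyl-4-hydroxy-5-methyl-2-pyrone with (S)-5,7-bis(benzyloxy)-8-formylflavanone, and a Hantzsch ester reduces the alkylidene in the same flask.
2. The pyrone ring is made separately by Claisen-type γ-acylation of the methyl 3-oxopentanoate dianion with a propionyl Weinreb amide, followed by lactonisation.
3. 8-CHO ⇐ oxidative cleavage of 8-propenyl ⇐ 8-allyl. The allyl group is placed by an aromatic Claisen rearrangement next to the phenol oxygen that becomes O1, which settles C8 against C6.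
4. The C2 stereocentre and ring B come from a rhodium-catalysed asymmetric 1,4-addition of PhB(OH)2 to the chromone.
5. Ring order: ring A is bought (phloroacetophenone), ring C is closed as a chromone through an enaminone, ring B is added, and the pyrone ring is attached last.

Reading of the target: (2S)-8-[(6-ethyl-4-hydroxy-5-methyl-2-oxo-2H-pyran-3-yl)methyl]-5,7-dihydroxy-2-phenylchroman-4-one, C24H22O7, with one stereocentre (C2, S).

## Route

**Step 1**
Reactants: 1 methyl 3-oxopentanoate; 2 N-methoxy-N-methylpropanamide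
Product: 4 methyl 4-methyl-3,5-dioxoheptanoate, via dilithium dianion 3 (not isolated)
Conditions: LiN(i-Pr)2 (2.2 equiv), THF, 0 °C, 45 min; then 2 (1.0 equiv), −78 to 0 °C; 1 M HCl quench
Reagents that add atoms: none
Why: In this Huckin–Weiler dianion acylation (crossed Claisen type) only the more basic γ-carbon of 3 attacks the amide carbonyl, and the Weinreb amide releases the ketone only on acidic quench, so over-addition and proton quench of the dianion are avoided (the labile C4 centre of 4 disappears in step 2).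

**Step 2**
Reactants: 4 methyl 4-methyl-3,5-dioxoheptanoate
Product: 5 6-ethyl-4-hydroxy-5-methyl-2H-pyran-2-one
Conditions: DBU (1.2 equiv), toluene, reflux, 6 h; then 1 M HCl
Reagents that add atoms: none
Why: This is the standard triketide-to-pyrone lactonisation, in which the C5 enol oxygen attacks the methyl ester and loss of methanol gives the stabilised 4-hydroxy-2-pyrone.

**Step 3**
Reactants: 6 2,4,6-trihydroxyacetophenone
Product: 7 1-[2,4-bis(benzyloxy)-6-hydroxyphenyl]ethanone
Conditions: BnBr (2.05 equiv), K2CO3 (2.2 equiv), DMF, 60 °C, 4 h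
Reagents that add atoms: benzyl bromide BrCc1ccccc1
Why: In this Williamson etherification the para OH and one of the two equivalent ortho OH groups react, while the last ortho OH is hydrogen-bonded to the acetyl group and is much less nucleophilic, so a single bis-ether forms.

**Step 4**
Reactants: 7 1-[2,4-bis(benzyloxy)-6-hydroxyphenyl]ethanone
Product: 8 1-[2-(allyloxy)-4,6-bis(benzyloxy)phenyl]ethanone
Conditions: allyl bromide (1.5 equiv), K2CO3 (2 equiv), DMF, 60 °C, 12 h
Reagents that add atoms: allyl bromide C=CCBr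
Why: Williamson etherification of the only remaining phenol goes to completion with excess reactive allylic halide at higher temperature despite the chelation.

**Step 5**
Reactants: 8 1-[2-(allyloxy)-4,6-bis(benzyloxy)phenyl]ethanone
Product: 9 1-[3-allyl-4,6-bis(benzyloxy)-2-hydroxyphenyl]ethanone
Conditions: N,N-diethylaniline, 200 °C, Ar, 4 h
Reagents that add atoms: none
Why: The [3,3] shift of the aromatic Claisen rearrangement delivers the allyl group to the single unsubstituted ortho carbon, so the carbon substituent sits next to the oxygen that becomes O1 (future C8).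

**Step 6**
Reactants: 9 1-[3-allyl-4,6-bis(benzyloxy)-2-hydroxyphenyl]ethanone
Product: 10 (E)-1-[3-allyl-4,6-bis(benzyloxy)-2-hydroxyphenyl]-3-(dimethylamino)prop-2-en-1-one
Conditions: DMF-DMA (3 equiv), toluene, 100 °C, 4 h
Reagents that add atoms: N,N-dimethylformamide dimethyl acetal COC(OC)N(C)C
Why: Enaminone formation by condensation of the acidic acetyl CH3 with the amide acetal is well established for 2-hydroxy-4,6-dialkoxyacetophenones and adds the future C2.

**Step 7**
Reactants: 10 (E)-1-[3-allyl-4,6-bis(benzyloxy)-2-hydroxyphenyl]-3-(dimethylamino)prop-2-en-1-one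
Product: 11 8-allyl-5,7-bis(benzyloxy)-4H-chromen-4-one
Conditions: conc. HCl (3 equiv), CH2Cl2, 25–40 °C, 1 h
Reagents that add atoms: none
Why: In this acid-promoted addition–elimination the only free phenol adds to the protonated enaminone β-carbon and dimethylamine leaves, which closes ring C as the chromone faster than the allyl group or benzyl ethers react.

**Step 8**
Reactants: 11 8-allyl-5,7-bis(benzyloxy)-4H-chromen-4-one
Product: 12 5,7-bis(benzyloxy)-8-[(E)-prop-1-enyl]-4H-chromen-4-one
Conditions: RuHCl(CO)(PPh3)3 (3 mol %), toluene, 100 °C, 6 h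
Reagents that add atoms: none
Why: Ruthenium-hydride olefin isomerisation (hydrometalation/β-hydride elimination) moves the terminal alkene to the more stable internal aryl-conjugated position under neutral conditions, and the E/Z ratio is irrelevant because the group is cleaved later.

**Step 9**
Reactants: 12 5,7-bis(benzyloxy)-8-[(E)-prop-1-enyl]-4H-chromen-4-one; 13 phenylboronic acid
Product: 14 (2S)-5,7-bis(benzyloxy)-2-phenyl-8-[(E)-prop-1-enyl]chroman-4-one
Conditions: 13 (3 equiv), preformed [Rh(OH)((S)-MeO-F12-BIPHEP)]2 (2 mol %), toluene/H2O 20:1, 30 °C, 12 h (ligand = (S)-6,6'-dimethoxybiphenyl-2,2'-diylbis[bis(3,4,5-trifluorophenyl)phosphine])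
Reagents that add atoms: none
Why: In this Hayashi–Miyaura asymmetric conjugate addition the phenyl-rhodium complex of the electron-poor (S)-bisphosphine inserts C2=C3 on the enone face that gives (S)-3-phenylcyclohexanone with (S)-BINAP, which maps to (2S) here, and the nearly neutral medium avoids retro-oxa-Michael racemisation (ee checked by chiral HPLC and raised by recrystallisation if needed).

**Step 10**
Reactants: 14 (2S)-5,7-bis(benzyloxy)-2-phenyl-8-[(E)-prop-1-enyl]chroman-4-one
Product: 16 (2S)-5,7-bis(benzyloxy)-4-oxo-2-phenylchromane-8-carbaldehyde, via vicinal diol 15 (not isolated)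
Conditions: OsO4 (3 mol %), NaIO4 (4 equiv), 2,6-lutidine (2 equiv), dioxane/H2O 3:1, 25 °C, 6 h
Reagents that add atoms: osmium tetroxide O=[Os](=O)(=O)=O (catalytic oxygen carrier); sodium periodate [Na+].[O-]I(=O)(=O)=O (terminal oxygen source)
Why: Lemieux–Johnson cleavage dihydroxylates the only alkene and periodate cleaves diol 15 to the aryl aldehyde under buffered, near-neutral conditions that leave the benzyl ethers, the ketone and C2 untouched.

**Step 11 (key fragment union)**
Reactants: 16 (2S)-5,7-bis(benzyloxy)-4-oxo-2-phenylchromane-8-carbaldehyde; 5 6-ethyl-4-hydroxy-5-methyl-2H-pyran-2-one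
Product: 18 (2S)-5,7-bis(benzyloxy)-8-[(6-ethyl-4-hydroxy-5-methyl-2-oxo-2H-pyran-3-yl)methyl]-2-phenylchroman-4-one, via arylidene pyrandione 17 (not isolated)
Conditions: 5 (1.1 equiv), Hantzsch ester (diethyl 2,6-dimethyl-1,4-dihydropyridine-3,5-dicarboxylate, 1.2 equiv), L-proline (20 mol %), CH2Cl2, 25–35 °C, 24–48 h
Reagents that add atoms: none
Why: The proline-catalysed Knoevenagel condensation (aldol-type addition of the pyrone C3 enol carbon to the aldehyde, then loss of water) joins the two fragments, and alkylidene 17 is reduced at once by hydride transfer from the Hantzsch ester (three-component reductive alkylation), which blocks Michael addition of a second pyrone, while the acidic pyrone buffers the medium so C2 is not epimerised.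

**Step 12**
Reactants: 18 (2S)-5,7-bis(benzyloxy)-8-[(6-ethyl-4-hydroxy-5-methyl-2-oxo-2H-pyran-3-yl)methyl]-2-phenylchroman-4-one
Product: 19 (2S)-8-[(6-ethyl-4-hydroxy-5-methyl-2-oxo-2H-pyran-3-yl)methyl]-5,7-dihydroxy-2-phenylchroman-4-one
Conditions: H2 (1 atm), 10% Pd/C, EtOAc/EtOH 1:1, 25 °C, stopped after uptake of 2 equiv H2
Reagents that add atoms: none
Why: Catalytic hydrogenolysis cleaves the two O-benzyl bonds under neutral conditions much faster than it affects the fully substituted pyrone, the bridging CH2, the aryl ketone or the cyclic C2–O bond, so the (2S) centre is retained.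

## Compound list

1 | methyl 3-oxopentanoate | CCC(=O)CC(=O)OC | starting material
2 | N-methoxy-N-methylpropanamide | CCC(=O)N(C)OC | starting material
3 | dilithium dianion of methyl 3-oxopentanoate | [Li+].[Li+].CC=C([O-])C=C([O-])OC | intermediate
4 | methyl 4-methyl-3,5-dioxoheptanoate (racemic, enolisable) | CCC(=O)C(C)C(=O)CC(=O)OC | intermediate
5 | 6-ethyl-4-hydroxy-5-methyl-2H-pyran-2-one | CCc1oc(=O)cc(O)c1C | intermediate
6 | 2,4,6-trihydroxyacetophenone | CC(=O)c1c(O)cc(O)cc1O | starting material
7 | 1-[2,4-bis(benzyloxy)-6-hydroxyphenyl]ethanone | CC(=O)c1c(O)cc(OCc2ccccc2)cc1OCc1ccccc1 | intermediate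
8 | 1-[2-(allyloxy)-4,6-bis(benzyloxy)phenyl]ethanone | CC(=O)c1c(OCC=C)cc(OCc2ccccc2)cc1OCc1ccccc1 | intermediate
9 | 1-[3-allyl-4,6-bis(benzyloxy)-2-hydroxyphenyl]ethanone | CC(=O)c1c(O)c(CC=C)c(OCc2ccccc2)cc1OCc1ccccc1 | intermediate
10 | (E)-1-[3-allyl-4,6-bis(benzyloxy)-2-hydroxyphenyl]-3-(dimethylamino)prop-2-en-1-one | CN(C)/C=C/C(=O)c1c(O)c(CC=C)c(OCc2ccccc2)cc1OCc1ccccc1 | intermediate
11 | 8-allyl-5,7-bis(benzyloxy)-4H-chromen-4-one | C=CCc1c(OCc2ccccc2)cc(OCc2ccccc2)c2c1occc2=O | intermediate
12 | 5,7-bis(benzyloxy)-8-[(E)-prop-1-enyl]-4H-chromen-4-one | C/C=C/c1c(OCc2ccccc2)cc(OCc2ccccc2)c2c1occc2=O | intermediate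
13 | phenylboronic acid | OB(O)c1ccccc1 | starting material
14 | (2S)-5,7-bis(benzyloxy)-2-phenyl-8-[(E)-prop-1-enyl]chroman-4-one | C/C=C/c1c(OCc2ccccc2)cc(OCc2ccccc2)c2c1O[C@H](c1ccccc1)CC2=O | intermediate
15 | (2S)-5,7-bis(benzyloxy)-8-(1,2-dihydroxypropyl)-2-phenylchroman-4-one (diol diastereomers) | CC(O)C(O)c1c(OCc2ccccc2)cc(OCc2ccccc2)c2c1O[C@H](c1ccccc1)CC2=O | intermediate
16 | (2S)-5,7-bis(benzyloxy)-4-oxo-2-phenylchromane-8-carbaldehyde | O=Cc1c(OCc2ccccc2)cc(OCc2ccccc2)c2c1O[C@H](c1ccccc1)CC2=O | intermediate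
17 | 3-{[(2S)-5,7-bis(benzyloxy)-4-oxo-2-phenylchroman-8-yl]methylidene}-6-ethyl-5-methyl-2H-pyran-2,4(3H)-dione | CCC1=C(C)C(=O)C(=Cc2c(OCc3ccccc3)cc(OCc3ccccc3)c3c2O[C@H](c2ccccc2)CC3=O)C(=O)O1 | intermediate
18 | (2S)-5,7-bis(benzyloxy)-8-[(6-ethyl-4-hydroxy-5-methyl-2-oxo-2H-pyran-3-yl)methyl]-2-phenylchroman-4-one | CCc1oc(=O)c(Cc2c(OCc3ccccc3)cc(OCc3ccccc3)c3c2O[C@H](c2ccccc2)CC3=O)c(O)c1C | intermediate
19 | (2S)-8-[(6-ethyl-4-hydroxy-5-methyl-2-oxo-2H-pyran-3-yl)methyl]-5,7-dihydroxy-2-phenylchroman-4-one | CCc1oc(=O)c(Cc2c(O)cc(O)c3c2O[C@H](c2ccccc2)CC3=O)c(O)c1C | target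

## Summary

Total step count: 12.
Longest linear sequence: 10 steps (steps 3–12, from 6 to 19). The pyrone branch (steps 1–2) joins at step 11.

## Steps most likely to fail

**(a) Step 9.** The chromone is electron-rich and substituted at C8, so it may react slowly or with reduced ee.

The fallback sets out from 9 and comes back at 14. Compound 9 is isomerised with RuHCl(CO)(PPh3)3 in toluene at 100 °C to 1-[4,6-bis(benzyloxy)-2-hydroxy-3-[(E)-prop-1-enyl]phenyl]ethanone F1. A Claisen–Schmidt aldol condensation with benzaldehyde (KOH, EtOH, 25 °C) gives (E)-1-[4,6-bis(benzyloxy)-2-hydroxy-3-[(E)-prop-1-enyl]phenyl]-3-phenylprop-2-en-1-one F2. NaOAc in refluxing EtOH closes the ring by oxa-Michael addition to racemic 5,7-bis(benzyloxy)-2-phenyl-8-[(E)-prop-1-enyl]chroman-4-one F3.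

The racemate is then resolved kinetically by asymmetric transfer hydrogenation with RuCl[(R,R)-TsDPEN](p-cymene), HCO2H/Et3N in EtOAc, run to about 55 % conversion. The (2R) ketone is reduced to (2R,4R)-5,7-bis(benzyloxy)-2-phenyl-8-[(E)-prop-1-enyl]chroman-4-ol F4. The untouched (2S) ketone is 14 and is separated by chromatography.

**(b) Step 11.** The aldehyde is flanked by two ortho oxygens and is electron-rich, so the condensation may stall.

The fallback sets out from 16 and comes back at 18. Only the aldehyde is reduced, with NaBH4 (0.3 equiv) in THF/MeOH at −40 °C, to (2S)-5,7-bis(benzyloxy)-8-(hydroxymethyl)-2-phenylchroman-4-one F5. This alcohol then alkylates C3 of pyrone 5 under acid catalysis (p-TsOH·H2O 10 mol %, CH2Cl2, 25 °C). The alkylation proceeds through the strongly stabilised trialkoxybenzyl cation, so it is a dehydrative SN1 benzylation of the 1,3-dicarbonyl-type nucleophile rather than a carbonyl condensation.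

**(c) Step 1.** C-acylation of a secondary γ-carbanion can give modest yields.

The fallback sets out from 1 and comes back at 4. The same dianion 3 is added to propanal at −78 °C in an aldol reaction, which is faster and cleaner than acylation. This gives methyl 5-hydroxy-4-methyl-3-oxoheptanoate F6 as a diastereomer mixture. Oxidation with Dess–Martin periodinane in CH2Cl2 then gives 4.

## Further compounds

F1 | step 9 | 1-[4,6-bis(benzyloxy)-2-hydroxy-3-[(E)-prop-1-enyl]phenyl]ethanone | C/C=C/c1c(O)c(C(C)=O)c(OCc2ccccc2)cc1OCc1ccccc1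
F2 | step 9 | (E)-1-[4,6-bis(benzyloxy)-2-hydroxy-3-[(E)-prop-1-enyl]phenyl]-3-phenylprop-2-en-1-one | C/C=C/c1c(O)c(C(=O)/C=C/c2ccccc2)c(OCc2ccccc2)cc1OCc1ccccc1
F3 | step 9 | racemic 5,7-bis(benzyloxy)-2-phenyl-8-[(E)-prop-1-enyl]chroman-4-one | C/C=C/c1c(OCc2ccccc2)cc(OCc2ccccc2)c2c1OC(c1ccccc1)CC2=O
F4 | step 9 | (2R,4R)-5,7-bis(benzyloxy)-2-phenyl-8-[(E)-prop-1-enyl]chroman-4-ol | C/C=C/c1c(OCc2ccccc2)cc(OCc2ccccc2)c2c1O[C@@H](c1ccccc1)C[C@H]2O
F5 | step 11 | (2S)-5,7-bis(benzyloxy)-8-(hydroxymethyl)-2-phenylchroman-4-one | OCc1c(OCc2ccccc2)cc(OCc2ccccc2)c2c1O[C@H](c1ccccc1)CC2=O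
F6 | step 1 | methyl 5-hydroxy-4-methyl-3-oxoheptanoate (diastereomer mixture) | CCC(O)C(C)C(=O)CC(=O)OC
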